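## Retrosynthetic overview

- Last operation: BCl3 removes the two benzyl ethers of ring B and, by chelation to the ester carbonyl, only the methyl ether next to the ester on ring A.
- Key disconnection: the ring A aryl–alkyl bond. The C12 chain, as an alkoxide-Grignard reagent, displaces one of the two equivalent ortho-methoxy groups of a 2,4,6-trimethoxybenzoate ester through a dearomatized magnesium ketene acetal.
- The trimethoxybenzoate is cut at the aryl–C(=O) bond: 2,4,6-trimethoxyphenyllithium (from 1,3,5-trimethoxybenzene) plus the imidazole-1-carboxylate of the ring B alcohol, so the hindered ester forms with retention at the carbinol.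
- Both (R)-carbinols come from Cu-catalysed opening of (R)-2-propyloxirane by chloroalkyl Grignard reagents; the ring B chain is attached first by Cu-catalysed coupling with 3,5-bis(benzyloxy)benzyl bromide.
- No ring is formed: both benzene rings are bought intact (ring A as 1,3,5-trimethoxybenzene, ring B as the benzyl bromide).

Assumption: the SMILES is taken as written, so both carbinol carbons are R, ring A carries a C12 chain (hydroxyl at C9 from the ring) and ring B a C11 chain (ester oxygen at C8); (R)-2-propyloxirane is bought in high ee.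

## Route

Step 1
Reactants: 1 1-bromo-5-chloropentane; 2 1,3-bis(benzyloxy)-5-(bromomethyl)benzene
Product: 4 1,3-bis(benzyloxy)-5-(6-chlorohexyl)benzene, via 5-chloropentylmagnesium bromide 3 (not isolated)
Conditions: 1, Mg, THF, 25 °C; then 2, Li2CuCl4 (3 mol %), THF, −78 → 0 °C
Reagents that add atoms: none
Why: Mg inserts selectively into the C–Br bond, and the Li2CuCl4-catalysed Kochi-type sp3–sp3 cross-coupling with the benzylic bromide is far faster than any reaction at the primary chloride; no stereocenter is formed.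

Step 2
Reactants: 4 1,3-bis(benzyloxy)-5-(6-chlorohexyl)benzene; 5 (R)-2-propyloxirane
Product: 7 (4R)-11-[3,5-bis(benzyloxy)phenyl]undecan-4-ol, via 6-[3,5-bis(benzyloxy)phenyl]hexylmagnesium chloride 6 (not isolated)
Conditions: Mg, I2 (cat.), THF, reflux; then CuI (10 mol %), 5, THF, −30 → 0 °C
Reagents that add atoms: none
Why: Cu-catalysed SN2 opening of the terminal epoxide by the primary Grignard reagent occurs at the CH2 carbon, so the C–O stereocenter of 5 is carried over untouched as the (4R)-carbinol.

Step 3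
Reactants: 7 (4R)-11-[3,5-bis(benzyloxy)phenyl]undecan-4-ol
Product: 8 (4R)-11-[3,5-bis(benzyloxy)phenyl]undecan-4-yl 1H-imidazole-1-carboxylate
Conditions: CDI (1.5 equiv), THF, 50 °C
Reagents that add atoms: 1,1'-carbonyldiimidazole (CDI), O=C(n1ccnc1)n1ccnc1
Why: Acyl transfer from CDI to the secondary alcohol gives the alkyl imidazole-1-carboxylate (azolide formation) without breaking the carbinol C–O bond, so the center stays R.

Step 4
Reactants: 8 (4R)-11-[3,5-bis(benzyloxy)phenyl]undecan-4-yl 1H-imidazole-1-carboxylate; 9 1,3,5-trimethoxybenzene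
Product: 11 (4R)-11-[3,5-bis(benzyloxy)phenyl]undecan-4-yl 2,4,6-trimethoxybenzoate, via 2,4,6-trimethoxyphenyllithium 10 (not isolated)
Conditions: 9, n-BuLi (1.05 equiv), TMEDA, THF, 0 → 25 °C; then 8, THF, −78 → 0 °C
Reagents that add atoms: none
Why: Directed ortho-lithiation of 9 (all ring C–H equivalent) followed by C-acylation of the aryllithium with the alkyl imidazole-1-carboxylate forms the hindered ester at the aryl–C(=O) bond with retention at the carbinol, and the di-ortho-methoxy ester resists a second addition at −78 °C.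

Step 5
Reactants: 5 (R)-2-propyloxirane; 12 1-bromo-7-chloroheptane
Product: 14 (4R)-12-chlorododecan-4-ol, via 7-chloroheptylmagnesium bromide 13 (not isolated)
Conditions: 12, Mg, THF, 25 °C; then CuI (10 mol %), 5, THF, −30 → 0 °C
Reagents that add atoms: none
Why: Selective Mg insertion into C–Br and Cu-catalysed SN2 opening of the epoxide at its CH2 carbon transfer the R configuration of 5 unchanged to the (4R)-carbinol while the primary chloride stays intact.

Step 6
Reactants: 11 (4R)-11-[3,5-bis(benzyloxy)phenyl]undecan-4-yl 2,4,6-trimethoxybenzoate; 14 (4R)-12-chlorododecan-4-ol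
Product: 18 (4R)-11-[3,5-bis(benzyloxy)phenyl]undecan-4-yl 2-[(9R)-9-hydroxydodecyl]-4,6-dimethoxybenzoate, via chloromagnesium 12-chlorododecan-4-olate 15 (not isolated), via chloromagnesium 12-(chloromagnesio)dodecan-4-olate 16 (not isolated), via dearomatized bis(chloromagnesium) ketene acetal adduct 17 (not isolated)
Conditions: 14 (2.5 equiv), i-PrMgCl (2.5 equiv), THF, 0 °C; Mg, I2 (cat.), THF, reflux; then 11, THF–toluene, 25 → 65 °C
Reagents that add atoms: none
Why: Proposed new method: the alkylmagnesium end of 16 chelates the ester carbonyl oxygen and one ortho-methoxy oxygen of 11 and adds to that methoxy-bearing ring carbon (chelation-directed 1,4-addition) to give the dearomatized magnesium ketene acetal 17, which expels MeOMgCl and rearomatizes, so one of two equivalent ortho-methoxy groups is replaced (mono-substitution because the product is more hindered and less electrophilic) while carbonyl attack is blocked by the two ortho substituents and the secondary alkoxy group; the closest known reaction types are the ester-mediated SNAr of ortho-methoxybenzoates with Grignard reagents (Hattori–Miyano) and the Meyers oxazoline SNAr, and no new stereocenter survives because the sp3 ring carbon of 17 becomes aromatic again.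

Step 7
Reactants: 18 (4R)-11-[3,5-bis(benzyloxy)phenyl]undecan-4-yl 2-[(9R)-9-hydroxydodecyl]-4,6-dimethoxybenzoate
Product: 19 5'-methoxy-integracin B [(4R)-11-(3,5-dihydroxyphenyl)undecan-4-yl 2-hydroxy-6-[(9R)-9-hydroxydodecyl]-4-methoxybenzoate]
Conditions: BCl3 (6 equiv), pentamethylbenzene (6 equiv), CH2Cl2, −78 → 0 °C; aqueous work-up
Reagents that add atoms: none
Why: Lewis-acid ether cleavage: BCl3 removes aryl benzyl ethers at low temperature (pentamethylbenzene traps the benzyl cation so ring B is not C-benzylated) and, through chelation with the ester carbonyl, only the ortho-methyl ether, leaving the para-methoxy group, the ester and both R centers untouched.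

## Compound list

1 | 1-bromo-5-chloropentane | ClCCCCCBr | starting material
2 | 1,3-bis(benzyloxy)-5-(bromomethyl)benzene (3,5-bis(benzyloxy)benzyl bromide) | BrCc1cc(OCc2ccccc2)cc(OCc2ccccc2)c1 | starting material
3 | 5-chloropentylmagnesium bromide | ClCCCCC[Mg]Br | intermediate
4 | 1,3-bis(benzyloxy)-5-(6-chlorohexyl)benzene | ClCCCCCCc1cc(OCc2ccccc2)cc(OCc2ccccc2)c1 | intermediate
5 | (R)-2-propyloxirane | CCC[C@@H]1CO1 | starting material
6 | 6-[3,5-bis(benzyloxy)phenyl]hexylmagnesium chloride | Cl[Mg]CCCCCCc1cc(OCc2ccccc2)cc(OCc2ccccc2)c1 | intermediate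
7 | (4R)-11-[3,5-bis(benzyloxy)phenyl]undecan-4-ol | CCC[C@@H](O)CCCCCCCc1cc(OCc2ccccc2)cc(OCc2ccccc2)c1 | intermediate
8 | (4R)-11-[3,5-bis(benzyloxy)phenyl]undecan-4-yl 1H-imidazole-1-carboxylate | CCC[C@@H](OC(=O)n1ccnc1)CCCCCCCc1cc(OCc2ccccc2)cc(OCc2ccccc2)c1 | intermediate
9 | 1,3,5-trimethoxybenzene | COc1cc(OC)cc(OC)c1 | starting material
10 | 2,4,6-trimethoxyphenyllithium | [Li]c1c(OC)cc(OC)cc1OC | intermediate
11 | (4R)-11-[3,5-bis(benzyloxy)phenyl]undecan-4-yl 2,4,6-trimethoxybenzoate | COc1cc(OC)c(C(=O)O[C@H](CCC)CCCCCCCc2cc(OCc3ccccc3)cc(OCc3ccccc3)c2)c(OC)c1 | intermediate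
12 | 1-bromo-7-chloroheptane | ClCCCCCCCBr | starting material
13 | 7-chloroheptylmagnesium bromide | ClCCCCCCC[Mg]Br | intermediate
14 | (4R)-12-chlorododecan-4-ol | CCC[C@@H](O)CCCCCCCCCl | intermediate
15 | chloromagnesium (4R)-12-chlorododecan-4-olate | CCC[C@@H](O[Mg]Cl)CCCCCCCCCl | intermediate
16 | chloromagnesium (4R)-12-(chloromagnesio)dodecan-4-olate (Normant-type alkoxide Grignard reagent) | CCC[C@@H](O[Mg]Cl)CCCCCCCC[Mg]Cl | intermediate
17 | dearomatized adduct of 16 at C2 of the benzoate ring of 11: bis(chloromagnesium) ketene acetal with a 2-alkyl-2,4,6-trimethoxycyclohexa-3,5-dien-1-ylidene ring, both carbinol centers R, mixture of epimers at the sp3 ring carbon | COC1(CCCCCCCC[C@@H](CCC)O[Mg]Cl)C=C(OC)C=C(OC)C1=C(O[Mg]Cl)O[C@H](CCC)CCCCCCCc1cc(OCc2ccccc2)cc(OCc2ccccc2)c1 | intermediate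
18 | (4R)-11-[3,5-bis(benzyloxy)phenyl]undecan-4-yl 2-[(9R)-9-hydroxydodecyl]-4,6-dimethoxybenzoate | CCC[C@@H](O)CCCCCCCCc1cc(OC)cc(OC)c1C(=O)O[C@H](CCC)CCCCCCCc1cc(OCc2ccccc2)cc(OCc2ccccc2)c1 | intermediate
19 | 5'-methoxy-integracin B, (4R)-11-(3,5-dihydroxyphenyl)undecan-4-yl 2-hydroxy-6-[(9R)-9-hydroxydodecyl]-4-methoxybenzoate | CCC[C@@H](O)CCCCCCCCc1cc(OC)cc(O)c1C(=O)O[C@H](CCC)CCCCCCCc1cc(O)cc(O)c1 | target

## Step count and risks

Total step count: 7. Longest linear sequence: 6 steps (steps 1, 2, 3, 4, 6, 7).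

Step 6 is the most likely to fail: the Grignard reagent may attack the ester carbonyl, or the twisted, electron-rich benzoate may not be electrophilic enough. The fallback sets out from 14 (through 16) and comes back at 18, making the aryl–alkyl bond before the aryl–carbonyl bond. Reagent 16, made from 14 as in step 6, is cross-coupled with bought 1-bromo-3,5-dimethoxybenzene (COc1cc(Br)cc(OC)c1; Pd(dppf)Cl2 3 mol %, THF, 60 °C, Kumada coupling) to give (4R)-12-(3,5-dimethoxyphenyl)dodecan-4-ol F1. NBS (MeCN, 0 °C) brominates the position ortho to the chain and para to a methoxy group to give (4R)-12-(2-bromo-3,5-dimethoxyphenyl)dodecan-4-ol F2. t-BuLi (3 equiv, THF, −78 °C) deprotonates the alcohol and exchanges bromine for lithium to give lithium (4R)-12-(2-lithio-3,5-dimethoxyphenyl)dodecan-4-olate F3, whose aryllithium carbon is acylated by imidazole carboxylate 8 (−78 → 0 °C) to give 18.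

Step 7 is second: BCl3 could also touch the para-methoxy group, the secondary ester or the free secondary alcohol, or debenzylation could stall. The fallback sets out from 18 and comes back at 19 in two orthogonal stages. Hydrogenolysis (H2 1 atm, Pd/C, EtOAc–EtOH, 25 °C) removes both benzyl ethers to give (4R)-11-(3,5-dihydroxyphenyl)undecan-4-yl 2-[(9R)-9-hydroxydodecyl]-4,6-dimethoxybenzoate F4. MgI2 etherate (toluene, 80 °C) then cleaves only the methyl ether chelated to the ester carbonyl and gives 19.

Step 4 is third: aryllithium 10 may add twice or attack a methoxy-bearing carbon of the product. The fallback sets out from 9 and 7 and comes back at 11, forming the ester C–O bond instead. Aryllithium 10 (from 9 as in step 4) is quenched with CO2 and acidified with HCl to give 2,4,6-trimethoxybenzoic acid F5. Oxalyl chloride (cat. DMF, CH2Cl2, 25 °C) converts it to 2,4,6-trimethoxybenzoyl chloride F6. Alcohol 7 is deprotonated with n-BuLi (THF, −78 °C) to lithium (4R)-11-[3,5-bis(benzyloxy)phenyl]undecan-4-olate F7, which is acylated by F6 (−78 → 25 °C) to give 11.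

## Further compounds

F1 | step 6 | (4R)-12-(3,5-dimethoxyphenyl)dodecan-4-ol | CCC[C@@H](O)CCCCCCCCc1cc(OC)cc(OC)c1
F2 | step 6 | (4R)-12-(2-bromo-3,5-dimethoxyphenyl)dodecan-4-ol | CCC[C@@H](O)CCCCCCCCc1cc(OC)cc(OC)c1Br
F3 | step 6 | lithium (4R)-12-(2-lithio-3,5-dimethoxyphenyl)dodecan-4-olate | CCC[C@@H](O[Li])CCCCCCCCc1cc(OC)cc(OC)c1[Li]
F4 | step 7 | (4R)-11-(3,5-dihydroxyphenyl)undecan-4-yl 2-[(9R)-9-hydroxydodecyl]-4,6-dimethoxybenzoate | CCC[C@@H](O)CCCCCCCCc1cc(OC)cc(OC)c1C(=O)O[C@H](CCC)CCCCCCCc1cc(O)cc(O)c1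
F5 | step 4 | 2,4,6-trimethoxybenzoic acid | COc1cc(OC)c(C(=O)O)c(OC)c1
F6 | step 4 | 2,4,6-trimethoxybenzoyl chloride | COc1cc(OC)c(C(Cl)=O)c(OC)c1
F7 | step 4 | lithium (4R)-11-[3,5-bis(benzyloxy)phenyl]undecan-4-olate | CCC[C@@H](O[Li])CCCCCCCc1cc(OCc2ccccc2)cc(OCc2ccccc2)c1
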